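**Strategy.** The route rests on cutting the bond between ring carbon C3 of the tetrahydrofuran (O1, C2–C5) and its exocyclic CH2O carbon. In one operation, the acyloxymethyl radical from iodomethyl O‑silyl‑p‑coumarate 13 adds to the β‑carbon of the 2,5‑dihydrofuran‑3‑yl aryl ketone 8 (Giese addition), anti to the C2 aryl group. Hydrogen transfer to the resulting C4 radical, anti to the new substituent, then sets the 3,4‑cis relationship. The step thus exploits the contiguous C2–C3–C4 stereotriad: the one catalytically set centre (C2) relays to C3 and C4, and then, through Felkin–Anh/chelate‑controlled reduction of the C4 aroyl group, to the carbinol centre. Enone 8 comes from an allylic ether by ring‑closing metathesis.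

Key step: step 10

Remarks on the chemistry: the target's tetrahydrofuran atoms are numbered O1, C2 (aryl), C3 (CH2O‑acyl), C4 (carbinol side chain), C5. "Ar" in names means 4‑(tert‑butyldimethylsilyloxy)‑3‑methoxyphenyl; both Ar groups come from the same protected vanillin 2. Zn(CH=CH2)2 and Zn(BH4)2 are assumed to be used as separately prepared, salt‑free stock solutions.

Step 1
Reactants: 1 vanillin
Product: 2 4‑(tert‑butyldimethylsilyloxy)‑3‑methoxybenzaldehyde
Conditions: TBSCl, imidazole, DMF, rt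
Reagents that add atoms: tert‑butyldimethylsilyl chloride CC(C)(C)[Si](C)(C)Cl
Why: Standard phenol silylation gives a protecting group that survives organometallic, radical and hydride steps and is removed by fluoride at the end.

Step 2
Reactants: 2 4‑(tert‑butyldimethylsilyloxy)‑3‑methoxybenzaldehyde
Product: 3 (S)‑1‑Ar‑prop‑2‑en‑1‑ol
Conditions: Zn(CH=CH2)2 (1.5 equiv), (2S)‑(−)‑3‑exo‑morpholinoisoborneol (5 mol %), toluene/hexane, 0 °C; aq. NH4Cl
Reagents that add atoms: divinylzinc C=C[Zn]C=C
Why: Amino‑alcohol‑catalysed enantioselective organozinc addition to an aldehyde, in which the chiral zinc amino‑alkoxide should deliver the vinyl group to the Si face and so set the (S) carbinol centre (future C2), the only stereocentre set by a catalyst.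

Step 3
Reactants: 3 (S)‑1‑Ar‑prop‑2‑en‑1‑ol; 4 2,3‑dibromopropene
Product: 5 (S)‑1‑Ar‑prop‑2‑enyl 2‑bromoprop‑2‑enyl ether
Conditions: NaH, Bu4NI (cat.), THF/DMF, 0 °C to rt
Reagents that add atoms: none
Why: Williamson etherification at the allylic C–Br bond only (the vinylic bromide is inert), with no bond to the stereocentre broken.

Step 4
Reactants: 5 (S)‑1‑Ar‑prop‑2‑enyl 2‑bromoprop‑2‑enyl ether; 2 4‑(tert‑butyldimethylsilyloxy)‑3‑methoxybenzaldehyde
Product: 6 1‑Ar‑2‑({[(S)‑1‑Ar‑prop‑2‑enyl]oxy}methyl)prop‑2‑en‑1‑ol (both carbinol epimers)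
Conditions: CrCl2 (4 equiv), NiCl2 (2 mol %), DMF, rt
Reagents that add atoms: none
Why: Nozaki–Hiyama–Kishi coupling, in which the alkenylchromium species (trivalent chromium) adds chemoselectively to the aldehyde; the new carbinol centre forms without control and is erased by the oxidation in step 6.

Step 5
Reactants: 6 diene carbinol
Product: 7 [(5S)‑5‑Ar‑2,5‑dihydrofuran‑3‑yl](Ar)methanol (both carbinol epimers)
Conditions: second‑generation Grubbs catalyst (5 mol %), CH2Cl2, 40 °C
Reagents that add atoms: none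
Why: Ring‑closing metathesis of the monosubstituted and the 1,1‑disubstituted alkene closes the five‑membered ring with loss of ethene and leaves the allylic stereocentre untouched.

Step 6
Reactants: 7 dihydrofuranyl carbinol
Product: 8 [(5S)‑5‑Ar‑2,5‑dihydrofuran‑3‑yl](Ar)methanone
Conditions: Dess–Martin periodinane, pyridine, CH2Cl2, 0 °C
Reagents that add atoms: none
Why: Dess–Martin oxidation of the allylic, benzylic alcohol under neutral conditions gives the cross‑conjugated enone without base that could deprotonate the doubly activated ring C–H next to oxygen.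

Step 7
Reactants: 9 (E)‑p‑coumaric acid
Product: 11 (E)‑3‑[4‑(tert‑butyldimethylsilyloxy)phenyl]acrylic acid, via bis‑silylated silyl ester 10 (not isolated)
Conditions: TBSCl (2.4 equiv), imidazole, DMF, rt; then AcOH/THF/H2O, rt
Reagents that add atoms: tert‑butyldimethylsilyl chloride CC(C)(C)[Si](C)(C)Cl
Why: Exhaustive silylation followed by selective hydrolysis of the far more labile silyl ester leaves the aryl silyl ether in place.

Step 8
Reactants: 11 (E)‑3‑[4‑(tert‑butyldimethylsilyloxy)phenyl]acrylic acid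
Product: 12 chloromethyl (E)‑3‑[4‑(tert‑butyldimethylsilyloxy)phenyl]acrylate
Conditions: ClCH2OSO2Cl, NaHCO3, Bu4NHSO4 (cat.), CH2Cl2/H2O, rt
Reagents that add atoms: chloromethyl chlorosulfate ClCOS(=O)(=O)Cl
Why: Phase‑transfer O‑alkylation of the carboxylate, which displaces chlorosulfate from the CH2 carbon; this installs the carbon that becomes the exocyclic CH2 of the target.

Step 9
Reactants: 12 chloromethyl ester
Product: 13 iodomethyl (E)‑3‑[4‑(tert‑butyldimethylsilyloxy)phenyl]acrylate
Conditions: NaI, acetone, rt, dark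
Reagents that add atoms: sodium iodide [Na+].[I-]
Why: Finkelstein exchange, driven by precipitation of NaCl, gives the iodide needed for fast halogen abstraction.

Step 10
Reactants: 8 dihydrofuranyl aryl ketone; 13 iodomethyl ester (1.5 equiv)
Product: 14 [(2S,3R,4R)‑2‑Ar‑4‑(Ar‑carbonyl)tetrahydrofuran‑3‑yl]methyl (E)‑3‑[4‑(tert‑butyldimethylsilyloxy)phenyl]acrylate
Conditions: (Me3Si)3SiH (1.6 equiv, slow addition), Et3B (cat.)/air, toluene, 0 °C
Reagents that add atoms: none
Why: Giese‑type reductive radical conjugate addition: (Me3Si)3Si• abstracts iodine from 13, and the acyloxymethyl radical adds to the enone β‑carbon of 8 (future C3), the closest precedents being additions of α‑oxygenated alkyl radicals to cyclic enones and butenolides. No ring is closed. C3 is controlled by the adjacent C2 aryl group, which blocks one face of the flat dihydrofuran so that the radical enters anti (2,3‑trans). C4 is set when the planar α‑aroyl radical takes hydrogen from the bulky silane on the face opposite the new C3 substituent (anti rule for cyclic radicals, the radical counterpart of kinetic ketonisation of exocyclic enols), which leaves the aroyl group cis to the CH2O group, the contra‑thermodynamic 3,4‑cis array the target needs. The step needs chemoselectivity for the enone over the cinnamate unit and suppression of premature reduction of the radical; the β‑aryl‑substituted, less electrophilic cinnamate is a poor acceptor, and slow silane addition at high enone concentration keeps hydrogen transfer to the primary radical slow. The neutral, base‑free conditions keep the activated C2–H of 8 and the epimerisable C4–H of 14 intact.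

Step 11
Reactants: 14 keto ester
Product: 15 [(2S,3R,4R)‑2‑Ar‑4‑[(S)‑Ar(hydroxy)methyl]tetrahydrofuran‑3‑yl]methyl (E)‑3‑[4‑(tert‑butyldimethylsilyloxy)phenyl]acrylate
Conditions: Zn(BH4)2, Et2O, −30 °C
Reagents that add atoms: none
Why: Substrate‑controlled hydride reduction of the aryl ketone, in which both the Felkin–Anh conformer (C3 branch as large group) and the zinc chelate between the carbonyl and ring O1 expose the same carbonyl face and should give the (S) carbinol, while the neutral reagent spares the cinnamate ester and the C4 stereocentre.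

Step 12
Reactants: 15 tris‑silyl ether
Product: 16 [(2S,3R,4R)‑2‑(4‑hydroxy‑3‑methoxyphenyl)‑4‑[(S)‑hydroxy(4‑hydroxy‑3‑methoxyphenyl)methyl]tetrahydrofuran‑3‑yl]methyl (E)‑3‑(4‑hydroxyphenyl)acrylate
Conditions: Bu4NF/AcOH (1:1, 3.5 equiv), THF, 0 °C
Reagents that add atoms: none
Why: Buffered fluoride cleaves the three aryl silyl ethers under near‑neutral conditions that should spare the ester, the benzylic ether and the benzylic alcohol.

**Compound list**

1 | vanillin | O=Cc1ccc(O)c(OC)c1 | starting material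
2 | 4‑(tert‑butyldimethylsilyloxy)‑3‑methoxybenzaldehyde | O=Cc1ccc(O[Si](C)(C)C(C)(C)C)c(OC)c1 | intermediate
3 | (S)‑1‑[4‑(tert‑butyldimethylsilyloxy)‑3‑methoxyphenyl]prop‑2‑en‑1‑ol | C=C[C@H](O)c1ccc(O[Si](C)(C)C(C)(C)C)c(OC)c1 | intermediate
4 | 2,3‑dibromopropene | C=C(Br)CBr | starting material
5 | tert‑butyl{4‑[(S)‑1‑(2‑bromoprop‑2‑enyloxy)prop‑2‑enyl]‑2‑methoxyphenoxy}dimethylsilane | C=C[C@H](OCC(Br)=C)c1ccc(O[Si](C)(C)C(C)(C)C)c(OC)c1 | intermediate
6 | 1‑Ar‑2‑({[(S)‑1‑Ar‑prop‑2‑enyl]oxy}methyl)prop‑2‑en‑1‑ol, both carbinol epimers | C=C[C@H](OCC(=C)C(O)c1ccc(O[Si](C)(C)C(C)(C)C)c(OC)c1)c1ccc(O[Si](C)(C)C(C)(C)C)c(OC)c1 | intermediate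
7 | [(5S)‑5‑Ar‑2,5‑dihydrofuran‑3‑yl](Ar)methanol, both carbinol epimers | OC(c1ccc(O[Si](C)(C)C(C)(C)C)c(OC)c1)C1=C[C@@H](c2ccc(O[Si](C)(C)C(C)(C)C)c(OC)c2)OC1 | intermediate
8 | [(5S)‑5‑Ar‑2,5‑dihydrofuran‑3‑yl](Ar)methanone | O=C(c1ccc(O[Si](C)(C)C(C)(C)C)c(OC)c1)C1=C[C@@H](c2ccc(O[Si](C)(C)C(C)(C)C)c(OC)c2)OC1 | intermediate
9 | (E)‑p‑coumaric acid | OC(=O)/C=C/c1ccc(O)cc1 | starting material
10 | tert‑butyldimethylsilyl (E)‑3‑[4‑(tert‑butyldimethylsilyloxy)phenyl]acrylate | CC(C)(C)[Si](C)(C)OC(=O)/C=C/c1ccc(O[Si](C)(C)C(C)(C)C)cc1 | intermediate (not isolated)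
11 | (E)‑3‑[4‑(tert‑butyldimethylsilyloxy)phenyl]acrylic acid | OC(=O)/C=C/c1ccc(O[Si](C)(C)C(C)(C)C)cc1 | intermediate
12 | chloromethyl (E)‑3‑[4‑(tert‑butyldimethylsilyloxy)phenyl]acrylate | ClCOC(=O)/C=C/c1ccc(O[Si](C)(C)C(C)(C)C)cc1 | intermediate
13 | iodomethyl (E)‑3‑[4‑(tert‑butyldimethylsilyloxy)phenyl]acrylate | ICOC(=O)/C=C/c1ccc(O[Si](C)(C)C(C)(C)C)cc1 | intermediate
14 | [(2S,3R,4R)‑2‑Ar‑4‑(Ar‑carbonyl)tetrahydrofuran‑3‑yl]methyl (E)‑3‑[4‑(tert‑butyldimethylsilyloxy)phenyl]acrylate | COc1cc(C(=O)[C@H]2CO[C@H](c3ccc(O[Si](C)(C)C(C)(C)C)c(OC)c3)[C@H]2COC(=O)/C=C/c2ccc(O[Si](C)(C)C(C)(C)C)cc2)ccc1O[Si](C)(C)C(C)(C)C | intermediate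
15 | [(2S,3R,4R)‑2‑Ar‑4‑[(S)‑Ar(hydroxy)methyl]tetrahydrofuran‑3‑yl]methyl (E)‑3‑[4‑(tert‑butyldimethylsilyloxy)phenyl]acrylate | COc1cc([C@@H](O)[C@H]2CO[C@H](c3ccc(O[Si](C)(C)C(C)(C)C)c(OC)c3)[C@H]2COC(=O)/C=C/c2ccc(O[Si](C)(C)C(C)(C)C)cc2)ccc1O[Si](C)(C)C(C)(C)C | intermediate
16 | [(2S,3R,4R)‑2‑(4‑hydroxy‑3‑methoxyphenyl)‑4‑[(S)‑hydroxy(4‑hydroxy‑3‑methoxyphenyl)methyl]tetrahydrofuran‑3‑yl]methyl (E)‑3‑(4‑hydroxyphenyl)acrylate | COc1cc([C@@H](O)[C@H]2CO[C@H](c3ccc(O)c(OC)c3)[C@H]2COC(=O)/C=C/c2ccc(O)cc2)ccc1O | target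

**Step count.** Total: 12 steps. Longest linear sequence: 9 steps (1, 2, 3, 4, 5, 6, 10, 11, 12); steps 7–9 form the side branch.

**Steps most likely to fail**

1. Step 10. Hydrogen transfer to the C4 radical may not discriminate the two faces well enough, because the C3 substituent is only a primary CH2 group and the C2 aryl group lies on the other face. The acyloxymethyl radical may also be reduced before it adds, or the silyl radical may add to the alkenes. Fallback, from 7 back to 14, with the C3–CH2 bond made intramolecularly so that the ring fusion enforces the cis relationship: 7 is silylated with (bromomethyl)chlorodimethylsilane (Et3N, DMAP, CH2Cl2) to the (bromomethyl)dimethylsilyl ether F1. Bu3SnH/AIBN (benzene, 80 °C, slow addition) then drives 6‑endo cyclisation of the silylmethyl radical onto the ring CH carbon, anti to the aryl group, with hydrogen transfer giving the cis‑fused bicyclic siloxane F2. Fluoride‑free Tamao oxidation (H2O2, KHCO3, THF/MeOH) gives the diol F3. Its primary alcohol is esterified selectively with acid 11 (EDC·HCl, DMAP, CH2Cl2, −20 °C) to the hydroxy ester F4. Dess–Martin oxidation of the benzylic alcohol then gives ketone 14.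

2. Step 4. Oxidative addition to the vinylic bromide may be slow, and the alkenylchromium species may lose the allylic alkoxide to give an allene, or homocouple. Fallback, from 5 back to 6, by a polar organolithium route instead of the chromium/nickel manifold: bromine–lithium exchange on 5 with t‑BuLi (2.1 equiv, Et2O, −78 °C) and immediate addition of aldehyde 2 at −78 °C, followed by NH4Cl quench, gives 6.

3. Step 11. Hydride delivery may be poorly face‑selective or favour the wrong face, and enolisation could scramble C4 before reduction. Fallback, from 14 back to 15, for the case where the undesired carbinol epimer dominates: the (R)‑carbinol epimer F5 is separated and inverted by Mitsunobu reaction with chloroacetic acid (PPh3, DIAD, toluene, 0 °C) to the (S)‑chloroacetate F6. Thiourea/NaHCO3 in EtOH then removes the chloroacetyl group without touching the cinnamate and gives 15.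

**Further compounds**

F1 | step 10 | (bromomethyl)dimethylsilyl ether of 7 (both carbinol epimers) | BrC[Si](C)(C)OC(c1ccc(O[Si](C)(C)C(C)(C)C)c(OC)c1)C1=C[C@@H](c2ccc(O[Si](C)(C)C(C)(C)C)c(OC)c2)OC1
F2 | step 10 | cis‑fused bicyclic siloxane (Si–CH2 on C3, Si–O on the carbinol carbon; carbinol epimers) | COc1cc(C(O[Si]3(C)C)[C@H]2CO[C@H](c4ccc(O[Si](C)(C)C(C)(C)C)c(OC)c4)[C@H]2C3)ccc1O[Si](C)(C)C(C)(C)C
F3 | step 10 | [(2S,3R,4R)‑2‑Ar‑4‑[Ar(hydroxy)methyl]tetrahydrofuran‑3‑yl]methanol (carbinol epimers) | COc1cc(C(O)[C@H]2CO[C@H](c3ccc(O[Si](C)(C)C(C)(C)C)c(OC)c3)[C@H]2CO)ccc1O[Si](C)(C)C(C)(C)C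
F4 | step 10 | primary (E)‑4‑silyloxycinnamate of F3 (carbinol epimers) | COc1cc(C(O)[C@H]2CO[C@H](c3ccc(O[Si](C)(C)C(C)(C)C)c(OC)c3)[C@H]2COC(=O)/C=C/c2ccc(O[Si](C)(C)C(C)(C)C)cc2)ccc1O[Si](C)(C)C(C)(C)C
F0 | step 4 | none | none
F5 | step 11 | (R)‑carbinol epimer of 15 | COc1cc([C@H](O)[C@H]2CO[C@H](c3ccc(O[Si](C)(C)C(C)(C)C)c(OC)c3)[C@H]2COC(=O)/C=C/c2ccc(O[Si](C)(C)C(C)(C)C)cc2)ccc1O[Si](C)(C)C(C)(C)C
F6 | step 11 | (S)‑chloroacetate of 15 | COc1cc([C@@H](OC(=O)CCl)[C@H]2CO[C@H](c3ccc(O[Si](C)(C)C(C)(C)C)c(OC)c3)[C@H]2COC(=O)/C=C/c2ccc(O[Si](C)(C)C(C)(C)C)cc2)ccc1O[Si](C)(C)C(C)(C)C
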